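**Plan**

- Retrosynthetic cuts: (i) the side-chain C3–C4 bond, by a syn-aldol of pentan-3-one onto a 2-substituted acrolein; (ii) both oxirane C–O bonds, by epoxidation of a cyclohexa-1,3-diene; (iii) the bond from pyrone C-6 to the quaternary ring carbon together with that carbon's C–CH3 bond, in one pot; (iv) the carbocycle is (R)-carvone and the pyrone comes from an oxoglutarate diester.
- Enabling feature: the quaternary carbon (C-4 of the 7-oxabicyclo[4.1.0]hept-2-ene) is next to the ring =CH (C-3), which can be written as a ketone C=O, so it is a ketone α-carbon. Pyrone C-6 is an O-substituted sp2 carbon β to the pyranone C=O, hence electrophilic (a vinylogous carbonate) when it carries OMe. The carbocycle has the p-menthane pattern (C-methyl on the sp2 carbon para to the carbon that bears the three-carbon branch).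
- Forward order: carvone → oxidised and protected isopropenyl → α′-methylation → Wharton 1,3-transposition (carbonyl moves to the other flank of the branch-bearing carbon; the new methyl becomes γ) → one-pot enolate pyronylation/methylation → γ-enolisation, triflate, reduction to the 1,3-diene → enal → epoxide → aldol.
- Stereochemistry: C-5 of carvone is bought. The quaternary centre follows by anti-alkylation (1,2-induction), the oxirane by attack anti to side chain and pyrone, and the two side-chain centres by an Ipc2B-controlled syn-aldol.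

Key step: step 10

Remark: centres that are planarised later (C-6 of 11, the oxirane of 12 and 13, the carbinol of 14, C-4 of 15 to 18) are written as the isomer expected to predominate; their epimers would converge on the same later compounds.

**Route**

Step 1
Reactants: 1 dimethyl 3-oxopentanedioate
Product: 3 dimethyl 2,4-dimethyl-3-oxopentanedioate, via monomethylated diester 2 (not isolated)
Conditions: MeI (2.1 equiv), K2CO3, acetone, reflux
Reagents that add atoms: iodomethane, CI
Why: Enolate C-alkylation of each doubly activated methylene of the β-keto diester under carbonate base should stop after one methyl per α-carbon, because the second alkylation at an already substituted carbon is slower.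

Step 2
Reactants: 3 dimethyl 2,4-dimethyl-3-oxopentanedioate
Product: 4 2,6-dimethoxy-3,5-dimethyl-4H-pyran-4-one
Conditions: oleum (20% SO3 in H2SO4), 0 °C → rt; then ice
Reagents that add atoms: none
Why: Acid-mediated cyclodehydration of a 3-oxoglutarate diester, in which one ester carbonyl oxygen closes on the other activated ester carbon and the water is taken up by SO3, should give the 2,6-dialkoxy-4-pyranone.

Step 3
Reactants: 5 (R)-(−)-carvone
Product: 6 (R)-5-(3-chloroprop-1-en-2-yl)-2-methylcyclohex-2-en-1-one (10-chlorocarvone)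
Conditions: Ca(OCl)2, CO2 (dry ice), CH2Cl2/H2O, 0 °C
Reagents that add atoms: calcium hypochlorite, [Ca+2].[O-]Cl.[O-]Cl
Why: Ene-type allylic chlorination by HOCl should take place at the electron-rich 1,1-disubstituted alkene with double-bond shift and leave the electron-poor enone and the stereocentre untouched.

Step 4
Reactants: 6 10-chlorocarvone
Product: 8 (R)-5-(3-hydroxyprop-1-en-2-yl)-2-methylcyclohex-2-en-1-one, via allylic acetate 7 (not isolated)
Conditions: KOAc, Bu4NI (cat.), DMF, 50 °C; then K2CO3 (cat.), MeOH, rt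
Reagents that add atoms: potassium acetate, CC(=O)[O-].[K+]
Why: SN2 displacement of the primary allylic chloride by acetate followed by mild transesterification should give the allylic alcohol without touching the enone.

Step 5
Reactants: 8 10-hydroxycarvone
Product: 9 (R)-5-[3-(tert-butyldimethylsilyloxy)prop-1-en-2-yl]-2-methylcyclohex-2-en-1-one
Conditions: TBSCl, imidazole, CH2Cl2, rt
Reagents that add atoms: tert-butyldimethylsilyl chloride, CC(C)(C)[Si](C)(C)Cl
Why: Standard silylation of the primary alcohol gives an ether that should withstand the later enolate, peroxide, hydrazine and palladium steps.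

Step 6
Reactants: 9 silyl ether of 10-hydroxycarvone
Product: 11 (5R,6S)-5-[3-(tert-butyldimethylsilyloxy)prop-1-en-2-yl]-2,6-dimethylcyclohex-2-en-1-one (6-methyl trans to the side chain), via lithium dienolate 10 (not isolated)
Conditions: LDA, THF, −78 °C; MeI, −78 → −20 °C
Reagents that add atoms: iodomethane, CI
Why: Kinetic α′-deprotonation of the enone and enolate alkylation anti to the C-5 substituent should give mainly the trans product, and the configuration of this centre is of no consequence because it becomes sp2 in step 11.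

Step 7
Reactants: 11 6-methyl enone
Product: 12 1,3-dimethyl-4-[3-(tert-butyldimethylsilyloxy)prop-1-en-2-yl]-7-oxabicyclo[4.1.0]heptan-2-one (oxirane trans to the side chain)
Conditions: 30% H2O2, NaOH (cat.), MeOH, 0 °C
Reagents that add atoms: hydrogen peroxide, OO
Why: Weitz–Scheffer nucleophilic epoxidation should take place only at the enone C=C, with hydroperoxide adding to the β-carbon anti to the side chain, and not at the isolated alkene.

Step 8
Reactants: 12 epoxy ketone
Product: 14 5-[3-(tert-butyldimethylsilyloxy)prop-1-en-2-yl]-2,4-dimethylcyclohex-2-en-1-ol (hydroxyl and 4-methyl trans to the side chain), via epoxy hydrazone 13 (not isolated)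
Conditions: N2H4·H2O, AcOH (cat.), MeOH, 0 °C → rt
Reagents that add atoms: none
Why: Wharton transposition (hydrazone formation, oxirane opening and loss of N2) should give the transposed allylic alcohol, and it is placed here because the pyrone of later intermediates should not survive hydrazine.

Step 9
Reactants: 14 transposed allylic alcohol
Product: 15 (4R,5R)-5-[3-(tert-butyldimethylsilyloxy)prop-1-en-2-yl]-2,4-dimethylcyclohex-2-en-1-one
Conditions: Dess–Martin periodinane, CH2Cl2, rt
Reagents that add atoms: none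
Why: Dess–Martin oxidation of the secondary allylic alcohol completes the 1,3-carbonyl transposition, which puts the methyl-bearing carbon in the γ-position and frees an α′-CH2 on the other flank of the branch-bearing carbon.

Step 10
Reactants: 15 transposed enone; 4 2,6-dimethoxy-3,5-dimethyl-4H-pyran-4-one
Product: 18 (4R,5R,6R)-5-[3-(tert-butyldimethylsilyloxy)prop-1-en-2-yl]-6-(6-methoxy-3,5-dimethyl-4-oxo-4H-pyran-2-yl)-2,4,6-trimethylcyclohex-2-en-1-one (pyrone cis and 6-methyl trans to the side chain), via kinetic lithium enolate 16 (not isolated), via pyronyl ketone lithium enolate 17 (not isolated)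
Conditions: LDA, THF, −78 °C; then 4 and LiHMDS, −78 → 0 °C; then MeI, DMPU, −40 → 0 °C
Reagents that add atoms: iodomethane, CI
Why: Proposed new method: the kinetic α′-enolate 16 should add through carbon to C-2 of 4, the β-carbon of a β-alkoxy enone (a vinylogous carbonate), and the adduct should expel methoxide (addition–elimination, in effect a vinylogous Claisen condensation), the closest known reaction types being the desymmetrising substitution of one methoxy group of 4 by organolithium carbon nucleophiles and the SNAr α-heteroarylation of ketone enolates. The substitution product is C–H acidic (α to the ketone and vinylogously α to the pyranone carbonyl), so LiHMDS should convert it at once into the planar enolate 17, which drives the condensation and shields the remaining methoxy group from a second substitution. Iodomethane should then alkylate C-6 of 17 on the face opposite to the neighbouring C-5 side chain, the sense known for the second α′-alkylation of carvone enolates, so that the new quaternary centre carries methyl trans and pyrone cis to the side chain (1,2-induction from the centre bought with carvone; the configuration formed in the first bond-forming event is erased in 17 and does not matter). No ring is closed. The step needs α′- over γ-deprotonation (LDA at −78 °C before 4 is added), C- over O-attack in both bond formations (lithium counter-ion, soft MeI) and mono-substitution of 4 (secured by enolate formation in the product).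

Step 11
Reactants: 18 quaternary pyronyl enone
Product: 20 5-[3-(tert-butyldimethylsilyloxy)prop-1-en-2-yl]-6-(6-methoxy-3,5-dimethyl-4-oxo-4H-pyran-2-yl)-2,4,6-trimethylcyclohexa-1,3-dien-1-yl trifluoromethanesulfonate (pyrone cis to the side chain), via potassium dienolate 19 (not isolated)
Conditions: KHMDS, THF, −78 → −40 °C; PhNTf2, → 0 °C
Reagents that add atoms: N-phenylbis(trifluoromethanesulfonimide), O=S(=O)(N(c1ccccc1)S(=O)(=O)C(F)(F)F)C(F)(F)F
Why: Because 18 has no α′-hydrogen, the base can only remove the γ-hydrogen at C-4, and O-triflation of the extended dienolate (vinyl triflate formation) should give the dienyl triflate while erasing the C-4 stereocentre.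

Step 12
Reactants: 20 dienyl triflate
Product: 21 6-{(1R,6R)-6-[3-(tert-butyldimethylsilyloxy)prop-1-en-2-yl]-1,3,5-trimethylcyclohexa-2,4-dien-1-yl}-2-methoxy-3,5-dimethyl-4H-pyran-4-one (pyrone cis to the side chain)
Conditions: Pd(OAc)2 (cat.), PPh3, HCO2H, n-Bu3N, DMF, 60 °C, dark
Reagents that add atoms: none
Why: Palladium-catalysed formate reduction of a vinyl triflate (oxidative addition, decarboxylation of the formate, C–H reductive elimination) should give the 1,3-diene, whose aromatisation is blocked by the quaternary carbon.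

Step 13
Reactants: 21 silyl diene
Product: 22 6-{(1R,6R)-6-(3-hydroxyprop-1-en-2-yl)-1,3,5-trimethylcyclohexa-2,4-dien-1-yl}-2-methoxy-3,5-dimethyl-4H-pyran-4-one
Conditions: TBAF, THF, 0 °C, dark
Reagents that add atoms: none
Why: Fluoride cleavage of the silyl ether is selective and should leave the diene and the pyrone untouched.

Step 14
Reactants: 22 diene alcohol
Product: 23 2-[(1S,6R)-6-(6-methoxy-3,5-dimethyl-4-oxo-4H-pyran-2-yl)-2,4,6-trimethylcyclohexa-2,4-dien-1-yl]prop-2-enal (pyrone cis to the side chain)
Conditions: MnO2, CH2Cl2, rt, dark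
Reagents that add atoms: none
Why: Manganese dioxide oxidises the primary allylic alcohol selectively to the 2-substituted acrolein, which also deactivates the exocyclic alkene towards the electrophilic oxidant of the next step.

Step 15
Reactants: 23 diene enal
Product: 24 2-[(1R,4R,5S,6S)-4-(6-methoxy-3,5-dimethyl-4-oxo-4H-pyran-2-yl)-2,4,6-trimethyl-7-oxabicyclo[4.1.0]hept-2-en-5-yl]prop-2-enal (oxirane trans to side chain and pyrone)
Conditions: DMDO, acetone, −40 → −20 °C, dark
Reagents that add atoms: dimethyldioxirane, CC1(C)OO1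
Why: Electrophilic epoxidation of a 1,3-diene under neutral conditions should take place at the trisubstituted C=C remote from the quaternary carbon and on the face opposite to the cis-disposed side chain and pyrone, while the enal alkene and the pyrone are electron-poor.

Step 16
Reactants: 24 epoxy enal
Product: 26 2-methoxy-3,5-dimethyl-6-{(1R,4R,5R,6S)-5-[(3R,4R)-3-hydroxy-4-methyl-5-oxohept-1-en-2-yl]-2,4,6-trimethyl-7-oxabicyclo[4.1.0]hept-2-en-4-yl}-4H-pyran-4-one (target), via boron aldolate 25 (not isolated)
Conditions: pentan-3-one, (+)-Ipc2BOTf [from (−)-α-pinene], i-Pr2NEt, CH2Cl2, −78 °C; then 24, −78 → −20 °C; MeOH, pH 7 buffer, 30% H2O2, 0 °C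
Reagents that add atoms: pentan-3-one, CCC(=O)CC
Why: The (Z)-boron enolate of pentan-3-one should add through a chair Zimmerman–Traxler transition state to give the syn-aldol, the (3R,4R) sense being set by the isopinocampheyl ligands (reagent control, Re-face attack on the aldehyde expected for the (+)-reagent) because the ring stereocentre is insulated by the sp2 carbon.

**Compound list**

1 | dimethyl 3-oxopentanedioate | COC(=O)CC(=O)CC(=O)OC | starting material
2 | dimethyl 2-methyl-3-oxopentanedioate (not isolated) | COC(=O)CC(=O)C(C)C(=O)OC | intermediate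
3 | dimethyl 2,4-dimethyl-3-oxopentanedioate (epimerisable mixture) | COC(=O)C(C)C(=O)C(C)C(=O)OC | intermediate
4 | 2,6-dimethoxy-3,5-dimethyl-4H-pyran-4-one | COc1oc(OC)c(C)c(=O)c1C | intermediate
5 | (R)-(−)-carvone | C=C(C)[C@H]1CC(=O)C(C)=CC1 | starting material
6 | (R)-5-(3-chloroprop-1-en-2-yl)-2-methylcyclohex-2-en-1-one | C=C(CCl)[C@H]1CC(=O)C(C)=CC1 | intermediate
7 | (R)-2-(4-methyl-5-oxocyclohex-3-en-1-yl)prop-2-en-1-yl acetate (not isolated) | C=C(COC(C)=O)[C@H]1CC(=O)C(C)=CC1 | intermediate
8 | (R)-5-(3-hydroxyprop-1-en-2-yl)-2-methylcyclohex-2-en-1-one | C=C(CO)[C@H]1CC(=O)C(C)=CC1 | intermediate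
9 | (R)-5-[3-(tert-butyldimethylsilyloxy)prop-1-en-2-yl]-2-methylcyclohex-2-en-1-one | C=C(CO[Si](C)(C)C(C)(C)C)[C@H]1CC(=O)C(C)=CC1 | intermediate
10 | lithium cross-conjugated dienolate of 9 (not isolated) | C=C(CO[Si](C)(C)C(C)(C)C)[C@H]1C=C(O[Li])C(C)=CC1 | intermediate
11 | (5R,6S)-5-[3-(tert-butyldimethylsilyloxy)prop-1-en-2-yl]-2,6-dimethylcyclohex-2-en-1-one | C=C(CO[Si](C)(C)C(C)(C)C)[C@H]1[C@H](C)C(=O)C(C)=CC1 | intermediate
12 | 1,3-dimethyl-4-[3-(tert-butyldimethylsilyloxy)prop-1-en-2-yl]-7-oxabicyclo[4.1.0]heptan-2-one, oxirane and 3-methyl trans to the side chain | C=C(CO[Si](C)(C)C(C)(C)C)[C@H]1[C@H](C)C(=O)[C@]2(C)O[C@@H]2C1 | intermediate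
13 | hydrazone of 12 (not isolated) | C=C(CO[Si](C)(C)C(C)(C)C)[C@H]1[C@H](C)C(=NN)[C@]2(C)O[C@@H]2C1 | intermediate
14 | 5-[3-(tert-butyldimethylsilyloxy)prop-1-en-2-yl]-2,4-dimethylcyclohex-2-en-1-ol, hydroxyl and 4-methyl trans to the side chain | C=C(CO[Si](C)(C)C(C)(C)C)[C@H]1[C@H](C)C=C(C)[C@H](O)C1 | intermediate
15 | (4R,5R)-5-[3-(tert-butyldimethylsilyloxy)prop-1-en-2-yl]-2,4-dimethylcyclohex-2-en-1-one | C=C(CO[Si](C)(C)C(C)(C)C)[C@H]1[C@H](C)C=C(C)C(=O)C1 | intermediate
16 | kinetic lithium enolate of 15, C1=C6 (not isolated) | C=C(CO[Si](C)(C)C(C)(C)C)[C@H]1[C@H](C)C=C(C)C(O[Li])=C1 | intermediate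
17 | lithium enolate of the 6-(6-methoxy-3,5-dimethyl-4-oxo-4H-pyran-2-yl) derivative of 15 (not isolated) | C=C(CO[Si](C)(C)C(C)(C)C)[C@H]1[C@H](C)C=C(C)C(O[Li])=C1c1oc(OC)c(C)c(=O)c1C | intermediate
18 | (4R,5R,6R)-5-[3-(tert-butyldimethylsilyloxy)prop-1-en-2-yl]-6-(6-methoxy-3,5-dimethyl-4-oxo-4H-pyran-2-yl)-2,4,6-trimethylcyclohex-2-en-1-one | C=C(CO[Si](C)(C)C(C)(C)C)[C@H]1[C@H](C)C=C(C)C(=O)[C@@]1(C)c1oc(OC)c(C)c(=O)c1C | intermediate
19 | potassium dienolate of 18, C1=C2 and C3=C4 (not isolated) | C=C(CO[Si](C)(C)C(C)(C)C)[C@H]1C(C)=CC(C)=C(O[K])[C@@]1(C)c1oc(OC)c(C)c(=O)c1C | intermediate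
20 | dienyl triflate: 5-[3-(tert-butyldimethylsilyloxy)prop-1-en-2-yl]-6-(6-methoxy-3,5-dimethyl-4-oxo-4H-pyran-2-yl)-2,4,6-trimethylcyclohexa-1,3-dien-1-yl trifluoromethanesulfonate, pyrone cis to the side chain | C=C(CO[Si](C)(C)C(C)(C)C)[C@H]1C(C)=CC(C)=C(OS(=O)(=O)C(F)(F)F)[C@@]1(C)c1oc(OC)c(C)c(=O)c1C | intermediate
21 | 6-{(1R,6R)-6-[3-(tert-butyldimethylsilyloxy)prop-1-en-2-yl]-1,3,5-trimethylcyclohexa-2,4-dien-1-yl}-2-methoxy-3,5-dimethyl-4H-pyran-4-one | C=C(CO[Si](C)(C)C(C)(C)C)[C@H]1C(C)=CC(C)=C[C@@]1(C)c1oc(OC)c(C)c(=O)c1C | intermediate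
22 | 6-{(1R,6R)-6-(3-hydroxyprop-1-en-2-yl)-1,3,5-trimethylcyclohexa-2,4-dien-1-yl}-2-methoxy-3,5-dimethyl-4H-pyran-4-one | C=C(CO)[C@H]1C(C)=CC(C)=C[C@@]1(C)c1oc(OC)c(C)c(=O)c1C | intermediate
23 | 2-[(1S,6R)-6-(6-methoxy-3,5-dimethyl-4-oxo-4H-pyran-2-yl)-2,4,6-trimethylcyclohexa-2,4-dien-1-yl]prop-2-enal | C=C(C=O)[C@H]1C(C)=CC(C)=C[C@@]1(C)c1oc(OC)c(C)c(=O)c1C | intermediate
24 | 2-[(1R,4R,5S,6S)-4-(6-methoxy-3,5-dimethyl-4-oxo-4H-pyran-2-yl)-2,4,6-trimethyl-7-oxabicyclo[4.1.0]hept-2-en-5-yl]prop-2-enal | C=C(C=O)[C@H]1[C@]2(C)O[C@@H]2C(C)=C[C@@]1(C)c1oc(OC)c(C)c(=O)c1C | intermediate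
25 | O-diisopinocampheylboryl aldolate of 26 (not isolated) | C=C([C@H](OB([C@H]2C[C@H]3C[C@@H]([C@@H]2C)C3(C)C)[C@H]2C[C@H]3C[C@@H]([C@@H]2C)C3(C)C)[C@@H](C)C(=O)CC)[C@H]1[C@]2(C)O[C@@H]2C(C)=C[C@@]1(C)c1oc(OC)c(C)c(=O)c1C | intermediate
26 | 2-methoxy-3,5-dimethyl-6-{(1R,4R,5R,6S)-5-[(3R,4R)-3-hydroxy-4-methyl-5-oxohept-1-en-2-yl]-2,4,6-trimethyl-7-oxabicyclo[4.1.0]hept-2-en-4-yl}-4H-pyran-4-one | C=C([C@H](O)[C@@H](C)C(=O)CC)[C@H]1[C@]2(C)O[C@@H]2C(C)=C[C@@]1(C)c1oc(OC)c(C)c(=O)c1C | target

**Step count and risks**

Total step count: 16. Longest linear sequence: 14 steps (steps 3 to 16, from (R)-carvone 5).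

1. Step 10 (the labelled step). What may go wrong: no C–C bond formation at the crowded vinylogous carbonate carbon, drift of the kinetic enolate to the γ-dienolate by proton transfer during a slow addition, or O-alkylation and loss of face selectivity in the methylation. Fallback with known chemistry, from 15 back to 18, builds the pyrone on the ring by the classical acylation and cyclisation sequence. Compound 15 is formylated (NaH, HCO2Et) to the hydroxymethylene ketone F1. This is C-methylated anti to the side chain (K2CO3, MeI, acetone) to the α-formyl α-methyl ketone F2. The dianion of methyl 2-methyl-3-oxopentanoate (NaH, then n-BuLi, THF, −78 °C) should add to the aldehyde and give the δ-hydroxy β-keto ester F3. Dess–Martin oxidation gives the triketo ester F4, DBU closes the 4-hydroxy-2-pyranone F5, and O-methylation with methyl fluorosulfonate, which is selective for the γ-pyrone, gives 18.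

2. Step 15. What may go wrong: attack at the other diene C=C or on the wrong face, or over-oxidation to a bis-epoxide. Fallback from 21 back to 24 uses the more sterically demanding osmium reagent and a diol-to-epoxide conversion with net retention. OsO4 (cat.)/NMO should give the cis-diol F6 on the open face of the C=C remote from the quaternary carbon. MeC(OMe)3/PPTS gives the cyclic orthoacetate F7. Me3SiCl opens it at the secondary allylic carbon with inversion to the chloro acetate F8. K2CO3/MeOH closes the oxirane with a second inversion to the epoxy silyl ether F9. TBAF gives the epoxy alcohol F10, and MnO2 gives 24.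

3. Step 16. What may go wrong: insufficient reagent control when the Ipc ligands are mismatched with the remote ring centre, or opening of the vinyl oxirane by the boron Lewis acid during a slow addition. Fallback from 24 back to 26 uses auxiliary control. The Evans syn-aldol of (R)-4-benzyl-3-propionyloxazolidin-2-one (Bu2BOTf, Et3N, CH2Cl2, −78 °C) should give the syn-aldol imide F11. MeONHMe·HCl/i-PrMgCl (THF, −20 °C) gives the Weinreb amide F12, and EtMgBr (THF, −78 → 0 °C) gives 26.

Further compounds
F1 | step 10 | 6-(hydroxymethylene) derivative of 15 | C=C(CO[Si](C)(C)C(C)(C)C)[C@H]1[C@H](C)C=C(C)C(=O)/C1=C\O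
F2 | step 10 | 6-formyl-6-methyl derivative of 15, formyl cis and methyl trans to the side chain | C=C(CO[Si](C)(C)C(C)(C)C)[C@H]1[C@H](C)C=C(C)C(=O)[C@@]1(C)C=O
F3 | step 10 | methyl 5-hydroxy-2,4-dimethyl-3-oxo-5-(ring C-6)pentanoate, mixture at the three new centres | C=C(CO[Si](C)(C)C(C)(C)C)[C@H]1[C@H](C)C=C(C)C(=O)[C@@]1(C)C(O)C(C)C(=O)C(C)C(=O)OC
F4 | step 10 | methyl 2,4-dimethyl-3,5-dioxo-5-(ring C-6)pentanoate | C=C(CO[Si](C)(C)C(C)(C)C)[C@H]1[C@H](C)C=C(C)C(=O)[C@@]1(C)C(=O)C(C)C(=O)C(C)C(=O)OC
F5 | step 10 | 6-(ring C-6)-4-hydroxy-3,5-dimethyl-2H-pyran-2-one | C=C(CO[Si](C)(C)C(C)(C)C)[C@H]1[C@H](C)C=C(C)C(=O)[C@@]1(C)c1oc(=O)c(C)c(O)c1C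
F6 | step 15 | cis-diol of 21 at the C=C remote from the quaternary carbon, both hydroxyls trans to the side chain | C=C(CO[Si](C)(C)C(C)(C)C)[C@H]1[C@](C)(O)[C@H](O)C(C)=C[C@@]1(C)c1oc(OC)c(C)c(=O)c1C
F7 | step 15 | cyclic methyl orthoacetate of F6, mixture at the orthoester carbon | C=C(CO[Si](C)(C)C(C)(C)C)[C@H]1[C@]2(C)OC(C)(OC)O[C@@H]2C(C)=C[C@@]1(C)c1oc(OC)c(C)c(=O)c1C
F8 | step 15 | tertiary acetate with secondary allylic chloride, chloride cis to the side chain | C=C(CO[Si](C)(C)C(C)(C)C)[C@H]1[C@](C)(OC(C)=O)[C@@H](Cl)C(C)=C[C@@]1(C)c1oc(OC)c(C)c(=O)c1C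
F9 | step 15 | silyl ether of the epoxy alcohol, oxirane trans to the side chain | C=C(CO[Si](C)(C)C(C)(C)C)[C@H]1[C@]2(C)O[C@@H]2C(C)=C[C@@]1(C)c1oc(OC)c(C)c(=O)c1C
F10 | step 15 | epoxy allylic alcohol | C=C(CO)[C@H]1[C@]2(C)O[C@@H]2C(C)=C[C@@]1(C)c1oc(OC)c(C)c(=O)c1C
F11 | step 16 | syn-aldol N-acyl (R)-4-benzyloxazolidin-2-one | C=C([C@H](O)[C@@H](C)C(=O)N1C(=O)OC[C@H]1Cc1ccccc1)[C@H]1[C@]2(C)O[C@@H]2C(C)=C[C@@]1(C)c1oc(OC)c(C)c(=O)c1C
F12 | step 16 | syn-aldol N-methoxy-N-methylamide | C=C([C@H](O)[C@@H](C)C(=O)N(C)OC)[C@H]1[C@]2(C)O[C@@H]2C(C)=C[C@@]1(C)c1oc(OC)c(C)c(=O)c1C
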